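A ratio is wanted before the next charge: product gained per free base added. The free base, the acid scavenger, is the setting to change, and the question is how far it pays and how long to wait.

| setting | maple | alder | south | north-west | north |
|---|---|---|---|---|---|
| electrophile | 0.050 M | 0.050 M | 0.050 M | 0.050 M | 0.050 M |
| nucleophile | 0.060 M | 0.060 M | 0.0600 M | 0.0600 M | 0.0600 M |
| free base | 0.010 M | 0.029 M | 0.0220 M | 0.0340 M | 0.0150 M |
| protic impurity | 0.025 M | 0.025 M | 0.0250 M | 0.0250 M | 0.0250 M |
| remark | run made earlier | run made earlier |  |  |  |
| time |  |  | 3.0 d | 3.0 d | 3.0 d |

- maple (time / h: electrophile / %, product / %): 10.0: 34.2, 66.0; 20.0: 35.1, 65.5; 25.0: 34.7, 63.5; 40.0: 36.1, 64.4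
- alder (time / h: electrophile / %, product / %): 10.0: 20.4, 79.8; 20.0: 20.4, 80.8; 25.0: 20.0, 80.3; 40.0: 21.4, 78.4

(each reading ± 1 percentage point)

- steps that have been proposed: nucleophile + protic impurity -> quenched reagent; nucleophile + acid set free <-> protonated nucleophile; electrophile + nucleophile <-> acid set free + product; acid set free + free base <-> salt of the base

- part of the electrophile that has reacted at the end, south
- part of the electrophile that has reacted at the end, north-west
- part of the electrophile that has reacted at the end, north
- what raising the concentration of free base from its lowest to its highest value here does to the part of the electrophile that has reacted (changes below 5 percentage points count as none) (it rises / it falls / no change)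

Maple and alder differ in free base. Over its four readings the maple run shows a mean of 65.0 % of the electrophile reacted, and the alder run 79.5 %. So the product gained per free base added, the gain per base, reads 0.381.

Follow one added free base. It catches one acid set free, which otherwise pairs with a nucleophile, so one nucleophile is spared. Beyond the base, a product costs two nucleophiles, one to react and one taken by its acid, so on this count one spared nucleophile is worth 0.5 of a product. The reading lies lower, and the spared nucleophile has a further fork, to the protic impurity.

My own line through the maple run gives 68.8 % for north, 74.1 % for south and 83.3 % for north-west, a spread of 15 percentage points. So the base is worth changing. The clock is not: from the first reading to the last, the electrophile drifts up 1.9 points in the maple run and 1 point in the alder run, against a scatter of 1 point. The run therefore stops at 3.0 d.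

The forecast says 68.8 % for north, 74.7 % for south and 84.7 % for north-west, and for the reacted part as the free base goes from lowest to highest it says: it rises. Its ground for the time is this: “Three days should add little, since the plateau is flat.” It meets my line at north and stands above it at south and north-west.

    nucleophile + protic impurity → quenched reagent (k = 1.60 × 10⁻⁴ /M/s)
    nucleophile + acid set free ⇌ protonated nucleophile, settled at all times (K = 1500 /M)
    electrophile + nucleophile ⇌ acid set free + product (K = 0.860, k = 0.00320 /M/s)
    acid set free + free base ⇌ salt of the base, settled at all times (K = 22000 /M)

North gives 66.2 %, south 72.1 % and north-west 82.0 %. From the lowest free base to the highest the answer is: it rises, by 16 points, so the forecast holds within its margins. North-west has not come to rest: at 30.0 d its reacted part is down to 71.3 %, so the forecast's 84.7 % would be wrong for a flask left that long, while quenched reagent climbs from 0.00647 M to 0.0193 M. The gain per base from north to north-west reads 0.415 at 3.0 d and 0.460 at 30.0 d. Carried from north's 53.9 % at 30.0 d, the read 0.381 puts south at 59.2 %, and south at that time stands at 60.2 %.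

The readings come from a simulation for substances that don't exist; the scatter is artificial.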